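**Retrosynthetic overview**
- Ring C is closed last. The O1–C2 bond comes from a 6-endo oxa-Michael closure of an open-chain, fully unprotected α-methylene deoxybenzoin, and C3 (R) is set in the same operation when a chiral acid protonates the resulting cyclic enol.
- The enone comes from α-methylenation of a tetra-MOM deoxybenzoin, followed by buffered MOM removal without protic acid.
- The deoxybenzoin comes from acylation of a ring-A aryllithium (ortho-lithiated phloroglucinol tris-MOM ether) with a chromenylacetic Weinreb amide.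
- The pyran ring (ring D) on ring B comes from a Claisen cyclisation of an aryl 1,1-dimethylpropargyl ether. The two ring-B oxygens are told apart by starting from the lactone of 2,4-dihydroxyphenylacetic acid.
- Ring order: rings A and B are bought, ring D is formed first, ring C last.

Assumption: the lactone used in step 1 is taken as a bought material, and step 9 uses whichever antipode of the acid gives 3R, which must be read from the first run.

**Step 1**
Reactants: 1 6-hydroxy-1-benzofuran-2(3H)-one
Product: 2 6-(methoxymethoxy)-1-benzofuran-2(3H)-one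
Conditions: MOMCl, i-Pr2NEt, CH2Cl2, 0 °C to rt
Reagents that add atoms: chloromethyl methyl ether COCCl
Why: Williamson-type O-alkylation of the phenol by the hard, oxocarbenium-like MOMCl under a weak amine base, which neither opens the aryl lactone nor alkylates its C3.

**Step 2**
Reactants: 2 6-(methoxymethoxy)-1-benzofuran-2(3H)-one
Product: 3 2-[2-hydroxy-4-(methoxymethoxy)phenyl]-N-methoxy-N-methylacetamide
Conditions: MeNH(OMe)·HCl, AlMe3, CH2Cl2, 0 °C to rt; aq. potassium sodium tartrate
Reagents that add atoms: N,O-dimethylhydroxylamine hydrochloride CNOC.Cl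
Why: Weinreb amidation (aluminium amide aminolysis) of an activated aryl lactone frees only the oxygen ortho to the side chain, so the two ring-B oxygens are now differentiated.

**Step 3**
Reactants: 3 2-[2-hydroxy-4-(methoxymethoxy)phenyl]-N-methoxy-N-methylacetamide; 4 3-chloro-3-methylbut-1-yne
Product: 5 N-methoxy-2-[4-(methoxymethoxy)-2-[(2-methylbut-3-yn-2-yl)oxy]phenyl]-N-methylacetamide
Conditions: K2CO3, KI, CuI (cat.), acetone, 55 °C
Reagents that add atoms: none
Why: copper-assisted O-alkylation of the single free, non-chelated phenoxide with a tertiary propargylic chloride (propargyl ether synthesis).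

**Step 4**
Reactants: 5 N-methoxy-2-[4-(methoxymethoxy)-2-[(2-methylbut-3-yn-2-yl)oxy]phenyl]-N-methylacetamide
Product: 7 N-methoxy-2-[5-(methoxymethoxy)-2,2-dimethyl-2H-chromen-8-yl]-N-methylacetamide, via ortho-allenylphenol 6 (not isolated)
Conditions: o-xylene, 140 °C, sealed tube
Reagents that add atoms: none
Why: aromatic propargyl Claisen rearrangement, then 1,5-H shift and oxa-6π electrocyclisation; only one ortho position is free, so the pyran closes on the oxygen next to the side chain.

**Step 5**
Reactants: 8 benzene-1,3,5-triol (phloroglucinol)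
Product: 9 1,3,5-tris(methoxymethoxy)benzene
Conditions: NaH, MOMCl, DMF, 0 °C to rt
Reagents that add atoms: chloromethyl methyl ether COCCl
Why: exhaustive Williamson O-alkylation of the triphenoxide with a hard electrophile that favours O- over C-alkylation.

**Step 6**
Reactants: 9 1,3,5-tris(methoxymethoxy)benzene; 7 N-methoxy-2-[5-(methoxymethoxy)-2,2-dimethyl-2H-chromen-8-yl]-N-methylacetamide
Product: 11 2-[5-(methoxymethoxy)-2,2-dimethyl-2H-chromen-8-yl]-1-[2,4,6-tris(methoxymethoxy)phenyl]ethan-1-one, via aryllithium 10 (not isolated)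
Conditions: n-BuLi, THF, 0 °C, 1 h; then 7, −78 to −20 °C; aq. NH4Cl
Reagents that add atoms: n-butyllithium [Li]CCCC (lithium stays only in 10, none in 11)
Why: directed ortho-metalation between two OMOM groups, then Weinreb ketone synthesis, in which the chelated tetrahedral adduct stops cleanly at the ketone.

**Step 7**
Reactants: 11 2-[5-(methoxymethoxy)-2,2-dimethyl-2H-chromen-8-yl]-1-[2,4,6-tris(methoxymethoxy)phenyl]ethan-1-one
Product: 13 2-[5-(methoxymethoxy)-2,2-dimethyl-2H-chromen-8-yl]-1-[2,4,6-tris(methoxymethoxy)phenyl]prop-2-en-1-one, via Mannich base 12 (not isolated)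
Conditions: CH2(NMe2)2, Ac2O, DMF, 60 °C
Reagents that add atoms: bis(dimethylamino)methane CN(C)CN(C)C (CH2 stays in 13, CH2NMe2 in 12)
Why: Mannich α-aminomethylation of the benzylic ketone by the iminium acetate formed in the flask, then N-acylation and β-elimination (α-methylenation); all phenols are capped, so the ring cannot close and ring A is not aminomethylated.

**Step 8**
Reactants: 13 2-[5-(methoxymethoxy)-2,2-dimethyl-2H-chromen-8-yl]-1-[2,4,6-tris(methoxymethoxy)phenyl]prop-2-en-1-one
Product: 15 2-(5-hydroxy-2,2-dimethyl-2H-chromen-8-yl)-1-(2,4,6-trihydroxyphenyl)prop-2-en-1-one, via tetrakis(trimethylsilyl) ether 14 (not isolated)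
Conditions: TMSOTf, 2,2'-bipyridyl, MeCN, 0 °C to rt; then H2O, 0 °C; cold pH 4 work-up, used at once
Reagents that add atoms: trimethylsilyl trifluoromethanesulfonate C[Si](C)(C)OS(=O)(=O)C(F)(F)F (silyl groups stay only in 14, none in 15)
Why: silyl triflate/bipyridyl cleavage of aryl MOM ethers to aryl silyl ethers, which water hydrolyses; the buffered, weakly acidic medium has no protic acid or base strong enough to close the enone or attack the chromene.

**Step 9**
Reactants: 15 2-(5-hydroxy-2,2-dimethyl-2H-chromen-8-yl)-1-(2,4,6-trihydroxyphenyl)prop-2-en-1-one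
Product: 17 (3R)-5,7-dihydroxy-3-(5-hydroxy-2,2-dimethyl-2H-chromen-8-yl)-2,3-dihydro-4H-chromen-4-one, via cyclic enol 16 (not isolated)
Conditions: 3,3'-bis(2,4,6-triisopropylphenyl)-1,1'-binaphthyl-2,2'-diyl hydrogen phosphate (10 mol%, the antipode that furnishes the 3R product), 4 Å MS, CH2Cl2/MTBE 4:1, 0.02 M, −30 °C
Reagents that add atoms: none
Why: Proposed new method: a chiral phosphoric acid-catalysed 6-endo oxa-Michael ring closure coupled to enantioselective protonation of the enol it generates. The acid bridges the ketone oxygen (P–OH donor) and the free, non-chelated ortho phenol (P=O acceptor), so the phenol oxygen adds to the terminal CH2 and forms the O1–C2 bond; the two ortho phenols are equivalent, so only one product can form. The species formed is the achiral cyclic enol 16, so closure that happens without the catalyst costs no selectivity, and C3 is set only when the enol ketonises. The phosphoric acid is several pKa units stronger than any phenol in the flask and acts as a bifunctional proton shuttle (P=O takes the enol O–H, P–OH delivers H to C3) inside the pocket of its two 2,4,6-triisopropylphenyl groups, which leaves one face of C3 open and is expected to give the 3R ketone. No base is present, so the labile α-aryl ketone centre is not epimerised after it forms. Closest known reaction types: the racemic amine-mediated closure of 2-hydroxyaryl α-methylene benzyl ketones to isoflavanones, and chiral Brønsted acid-catalysed enantioselective protonation of silyl enol ethers and of enols formed in conjugate addition–protonation cascades.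

**Compound list**
1 | 6-hydroxy-1-benzofuran-2(3H)-one | O=C1Cc2ccc(O)cc2O1 | starting material
2 | 6-(methoxymethoxy)-1-benzofuran-2(3H)-one | O=C1Cc2ccc(OCOC)cc2O1 | intermediate
3 | 2-[2-hydroxy-4-(methoxymethoxy)phenyl]-N-methoxy-N-methylacetamide | CON(C)C(=O)Cc1ccc(OCOC)cc1O | intermediate
4 | 3-chloro-3-methylbut-1-yne | CC(C)(Cl)C#C | starting material
5 | N-methoxy-2-[4-(methoxymethoxy)-2-[(2-methylbut-3-yn-2-yl)oxy]phenyl]-N-methylacetamide | CON(C)C(=O)Cc1ccc(OCOC)cc1OC(C)(C)C#C | intermediate
6 | 2-[2-hydroxy-4-(methoxymethoxy)-3-(3-methylbuta-1,2-dien-1-yl)phenyl]-N-methoxy-N-methylacetamide | CON(C)C(=O)Cc1ccc(OCOC)c(C=C=C(C)C)c1O | intermediate (not isolated)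
7 | N-methoxy-2-[5-(methoxymethoxy)-2,2-dimethyl-2H-chromen-8-yl]-N-methylacetamide | CON(C)C(=O)Cc1ccc(OCOC)c2C=CC(C)(C)Oc12 | intermediate
8 | benzene-1,3,5-triol (phloroglucinol) | Oc1cc(O)cc(O)c1 | starting material
9 | 1,3,5-tris(methoxymethoxy)benzene | COCOc1cc(OCOC)cc(OCOC)c1 | intermediate
10 | [2,4,6-tris(methoxymethoxy)phenyl]lithium | [Li]c1c(OCOC)cc(OCOC)cc1OCOC | intermediate (not isolated)
11 | 2-[5-(methoxymethoxy)-2,2-dimethyl-2H-chromen-8-yl]-1-[2,4,6-tris(methoxymethoxy)phenyl]ethan-1-one | COCOc1cc(OCOC)c(C(=O)Cc2ccc(OCOC)c3C=CC(C)(C)Oc23)c(OCOC)c1 | intermediate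
12 | racemic 3-(dimethylamino)-2-[5-(methoxymethoxy)-2,2-dimethyl-2H-chromen-8-yl]-1-[2,4,6-tris(methoxymethoxy)phenyl]propan-1-one | COCOc1cc(OCOC)c(C(=O)C(CN(C)C)c2ccc(OCOC)c3C=CC(C)(C)Oc23)c(OCOC)c1 | intermediate (not isolated)
13 | 2-[5-(methoxymethoxy)-2,2-dimethyl-2H-chromen-8-yl]-1-[2,4,6-tris(methoxymethoxy)phenyl]prop-2-en-1-one | COCOc1cc(OCOC)c(C(=O)C(=C)c2ccc(OCOC)c3C=CC(C)(C)Oc23)c(OCOC)c1 | intermediate
14 | 2-[2,2-dimethyl-5-(trimethylsilyloxy)-2H-chromen-8-yl]-1-[2,4,6-tris(trimethylsilyloxy)phenyl]prop-2-en-1-one | C=C(C(=O)c1c(O[Si](C)(C)C)cc(O[Si](C)(C)C)cc1O[Si](C)(C)C)c1ccc(O[Si](C)(C)C)c2C=CC(C)(C)Oc12 | intermediate (not isolated)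
15 | 2-(5-hydroxy-2,2-dimethyl-2H-chromen-8-yl)-1-(2,4,6-trihydroxyphenyl)prop-2-en-1-one | C=C(C(=O)c1c(O)cc(O)cc1O)c1ccc(O)c2C=CC(C)(C)Oc12 | intermediate
16 | 3-(5-hydroxy-2,2-dimethyl-2H-chromen-8-yl)-2H-chromene-4,5,7-triol (achiral enol) | OC1=C(c2ccc(O)c3C=CC(C)(C)Oc23)COc2cc(O)cc(O)c12 | intermediate (not isolated)
17 | (3R)-5,7-dihydroxy-3-(5-hydroxy-2,2-dimethyl-2H-chromen-8-yl)-2,3-dihydro-4H-chromen-4-one | CC1(C)C=Cc2c(O)ccc([C@@H]3COc4cc(O)cc(O)c4C3=O)c2O1 | target

**Step count and risks**
Total steps: 9. Longest linear sequence: 8 (steps 1, 2, 3, 4, 6, 7, 8, 9).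

Three steps most likely to fail:

- **Step 9 (new ring closure/protonation).** The risks are low enantioselectivity, or ketonisation of the enol by the phenols instead of by the chiral acid. The fallback uses known chemistry and sets out from 15. Catalytic Et3N in THF at rt closes 15 to racemic 5,7-dihydroxy-3-(5-hydroxy-2,2-dimethyl-2H-chromen-8-yl)-2,3-dihydro-4H-chromen-4-one F1. Preparative HPLC on an amylose tris(3,5-dimethylphenylcarbamate) phase separates the enantiomers and returns to the route at 17. The other enantiomer, (3S)-5,7-dihydroxy-3-(5-hydroxy-2,2-dimethyl-2H-chromen-8-yl)-2,3-dihydro-4H-chromen-4-one F2, is racemised back to F1 with Et3N in warm THF and recycled.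

- **Step 8 (release of the free enone).** The risk is that 15 closes and ketonises during deprotection or work-up, giving racemic material before the catalyst is present. The fallback sets out from 13. TESOTf and 2,2'-bipyridyl in MeCN exchange the four MOM groups for triethylsilyl groups to give 2-[2,2-dimethyl-5-(triethylsilyloxy)-2H-chromen-8-yl]-1-[2,4,6-tris(triethylsilyloxy)phenyl]prop-2-en-1-one F3, which can be chromatographed and stored. Et3N·3HF in THF at −20 °C then frees the phenols under weakly acidic fluoride conditions immediately before step 9, returning to the route at 15.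

- **Step 6 (aryllithium on an enolisable Weinreb amide).** The risk is that the hindered aryllithium deprotonates the benzylic CH2 instead of adding. The fallback sets out from 7. i-Bu2AlH in THF at −78 °C reduces 7 to [5-(methoxymethoxy)-2,2-dimethyl-2H-chromen-8-yl]acetaldehyde F4, used crude. Aryllithium 10 (from 9) adds to the more electrophilic aldehyde at −78 °C to give racemic 2-[5-(methoxymethoxy)-2,2-dimethyl-2H-chromen-8-yl]-1-[2,4,6-tris(methoxymethoxy)phenyl]ethan-1-ol F5. Dess–Martin periodinane with NaHCO3 in CH2Cl2 oxidises F5 to the ketone, returning to the route at 11.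

**Further compounds**
F1 | step 9 | racemic 5,7-dihydroxy-3-(5-hydroxy-2,2-dimethyl-2H-chromen-8-yl)-2,3-dihydro-4H-chromen-4-one | CC1(C)C=Cc2c(O)ccc(C3COc4cc(O)cc(O)c4C3=O)c2O1
F2 | step 9 | (3S)-5,7-dihydroxy-3-(5-hydroxy-2,2-dimethyl-2H-chromen-8-yl)-2,3-dihydro-4H-chromen-4-one | CC1(C)C=Cc2c(O)ccc([C@H]3COc4cc(O)cc(O)c4C3=O)c2O1
F3 | step 8 | 2-[2,2-dimethyl-5-(triethylsilyloxy)-2H-chromen-8-yl]-1-[2,4,6-tris(triethylsilyloxy)phenyl]prop-2-en-1-one | C=C(C(=O)c1c(O[Si](CC)(CC)CC)cc(O[Si](CC)(CC)CC)cc1O[Si](CC)(CC)CC)c1ccc(O[Si](CC)(CC)CC)c2C=CC(C)(C)Oc12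
F4 | step 6 | [5-(methoxymethoxy)-2,2-dimethyl-2H-chromen-8-yl]acetaldehyde | O=CCc1ccc(OCOC)c2C=CC(C)(C)Oc12
F5 | step 6 | racemic 2-[5-(methoxymethoxy)-2,2-dimethyl-2H-chromen-8-yl]-1-[2,4,6-tris(methoxymethoxy)phenyl]ethan-1-ol | COCOc1cc(OCOC)c(C(O)Cc2ccc(OCOC)c3C=CC(C)(C)Oc23)c(OCOC)c1
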